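**Proposed synthesis of (2S)-5,7-dihydroxy-2-[4-hydroxy-3-methoxy-5-(3-methylbut-2-en-1-yl)phenyl]chroman-4-one (18) by an o-quinone methide/styrene cycloaddition**

## Analysis of the target

The target is a flavanone. Ring A is a phloroglucinol-type ring (C4a to C8a) with free hydroxyls at C5 and C7, fused to the dihydropyranone ring C (O1, C2, C3, C4). Ring B sits on C2 and carries a free 4'-hydroxyl between a 3'-methoxy group and a 5'-prenyl chain. C2 is the only stereocentre and has the (S) configuration (read from the SMILES: O1 > C1' > C3 > H). It is benzylic, bonded to O1 and β to the ketone, and has no neighbouring centre to relay from, so a catalyst or reagent must set it. Once the ketone is present, ring C can open to the 2'-hydroxychalcone by retro-oxa-Michael reaction under base, and more slowly under acid or heat, which racemises C2. The prenyl alkene excludes hydrogenation and strong electrophiles, and next to a free phenol it cyclises under acid to a 2,2-dimethylchroman; the free phenols and ring A are also oxidant-sensitive. The difficulty is therefore to create C2 enantioselectively on an acid-, base- and oxidant-sensitive frame and then to keep it. The strategy rests on ring C: cutting O1–C2 and C3–C4 divides it into the four-atom heterodiene O1–C8a–C4a–C4 (an o-quinone methide of ring A) and the two-carbon unit C2–C3 (the vinyl group of a ring B styrene). This builds the skeleton at the flavan level, so C4 must later be raised from CH2 to C=O, and the oxygens at C5, C7 and C8a provide the activation for that.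

## Retrosynthetic reasoning

**Deprotection (18 ⇒ 17 ⇒ 16).** Only oxygen–protecting-group bonds are cut. The two acetal ethers on ring A of 16 need acid and the silyl ether on ring B needs fluoride. The acetals go first, giving 17, because a silylated 4'-oxygen cannot add to the neighbouring prenyl alkene under acid. The silyl group then leaves under buffered fluoride to give 18, so the ketone never meets base.

**Oxidation level of C4 (16 ⇒ 15 ⇒ 14).** No skeletal bond changes; the C4 carbonyl is taken back to carbinol 15 and then to the methylene group of flavan 14. The cut is placed here because C4–H of 14 is benzylic to a ring with oxygen at C5, C7 and C8a, so hydride abstraction gives a cation with three donors. C2–H and the prenyl CH2 have weaker support. The gain is that the ring-forming step runs at the flavan level, where no ketone exists and C2 cannot racemise by ring opening. Forward, the oxidation must stay at C4 and the cation must be hydrated, not deprotonated at C3.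

**Ring C (14 ⇒ 13 + 12; 13 ⇒ 3).** O1–C2 and C3–C4 are cut together in a retro-(4+2) step. This pair gives two fragments of matched polarity: heterodiene 13, electrophilic at the carbon that becomes C4, and styrene 12, nucleophilic at its terminal carbon (future C3) and able to carry positive charge at the future C2. Compound 13 is too reactive to handle and is traced to the o-hydroxybenzyl alcohol 3 by dehydration. One ring, two bonds and the stereocentre are gained in a single operation. Forward, a chiral acid has to generate 13 and decide which face of the vinyl group becomes bonded to O1.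

**Ring A fragment (3 ⇒ 2 ⇒ 1).** Compound 3 is the reduction product of salicylaldehyde 2, which comes from 1 by acetal protection of two of its three hydroxyls. The hydroxyl left free is the one needed as O1, and it is spared naturally because it is hydrogen-bonded to the aldehyde.

**Ring B fragment (12 ⇒ 11 ⇒ 10).** The vinyl group is cut at its double bond (Wittig methylenation of aldehyde 11), and the silyl ether of 11 is cut back to phenol 10. The aldehyde is kept until this point because it comes with the starting material and tolerates the steps that build the prenyl group.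

**Prenyl group (10 ⇒ 9 ⇒ 8 ⇒ 7 ⇒ 4 + 6; 6 ⇒ 5).** The aryl–CH2 bond of the prenyl chain is cut by a retro-Claisen step: 10 is the tautomer of dienone 9, which arises by a [3,3] shift from the tertiary allyl ether 8. This is preferred to direct C-alkylation of a phenol, which gives O/C mixtures, because the shift can deliver the chain only to the one free ortho carbon. Compound 8 comes from alkyne 7 by semihydrogenation, and 7 from O-alkylation of vanillin 4 with the activated ester 6 of alkynol 5.

## Alternatives that were turned down

**Alternative 1:** The cut is at C8a–O1 and C4a–C4, so ring A arrives as aryne A2 and the rest (C2, C3, C4, ring B and the C2 oxygen) as the chiral β-silyloxy acid A1. In the forward step, fluoride-generated A2 inserts into the acyl C–OH bond of A1 to give the o-hydroxyaryl ketone A3, which is still open-chain. Desilylation and a Mitsunobu-type closure with inversion, (R) to (2S), would follow.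
- For: it is convergent, C4 arrives as the ketone so no late C–H oxidation is needed, and the C2 configuration would come from dependable asymmetric aldol or ketone-reduction chemistry. On these points it is stronger than the chosen route. The regiochemistry is also sound, since the ether next to the aryne bond sends the oxygen nucleophile to the remote aryne carbon and puts the acyl group between the hydroxyl and an ether.
- Against: A3 is a β-silyloxy ketone with acidic α-hydrogens, formed in a basic fluoride medium, so E1cB loss of the silyloxy group would erase the stereocentre. The closure must then displace a benzylic oxygen para to an ether oxygen with clean inversion, where ionisation gives racemate. A1 and the source of A2 each need several steps, and ring C is still open after the key step.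
- Comparison: the chosen route closes ring C and sets C2 in one operation from two simpler fragments, and pays for this with the later oxidation at C4.

**Alternative 2:** The cut is at C2–C3. Enol acetal A4 holds the ring B carbon as an acetal between O1 and an enol oxygen. An acid ionises the acetal C–O(enol) bond, and the enolate carbon then adds back to the oxocarbenium carbon (Petasis–Ferrier O-to-C rearrangement) to give flavanone A5 directly.
- For: the ketone is delivered at the right oxidation level with all three phenols as silyl ethers, so a single fluoride step would finish. In end-game step economy it is stronger than the chosen route, which needs two oxidation steps and two deprotections.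
- Against: enantioselection would require a chiral counter-anion to control recombination of an enolate with an O-aryl oxocarbenium ion, and only the racemic Lewis-acid version of this rearrangement is dependable. The flavanone forms under acid with the ring-opening path available, so any enantiomeric excess could erode. A4 is an acid-labile enol acetal that needs a titanium-mediated carbonyl methylenation.
- Comparison: the chosen route offers an enantioselective ring closure of an established catalytic type, carried out at the flavan level where C2 is configurationally safe.

**Alternative 3:** The cuts are at C4a–C4, C4–C3 and O1–C2 at the flavone level. Iodophenol A6, carbon monoxide A7 and aryl acetylene A8 are joined under palladium catalysis with an amine to flavone A9. C2 would then be created by asymmetric reduction of the C2=C3 bond.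
- For: three components are joined in one robust step, A9 is a stable achiral intermediate, and the stereocentre is set last. In convergence and reliability of bond formation it is stronger than the chosen route.
- Against: the enantioselective step is reduction of a β-aryl, β-oxy enone that behaves as a vinylogous ester and is further deactivated by two ring A oxygens. Catalysts strong enough to hydrogenate it would also saturate the prenyl alkene and over-reduce the ketone. In the carbonylation, five-membered closure competes with six-membered closure.
- Comparison: the chosen route fixes C2 while the skeleton forms and uses no reductant that could touch the prenyl group.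

Key step: step 8

Assumption: whichever enantiomer of the phosphoric acid gives the (2S)-flavan is taken. The sense of induction cannot be derived from structure for a methide without a substituent on the methide carbon.

## Route

Step 1
Reactants: 1 2,4,6-trihydroxybenzaldehyde
Product: 2 2-hydroxy-4,6-bis(methoxymethoxy)benzaldehyde
Conditions: MOMCl (2.2 equiv), i-Pr2NEt, CH2Cl2, 0 °C → rt
Reagents that add atoms: chloromethyl methyl ether (MOMCl), COCCl
Why: Selective O-alkylation of a polyhydroxy aryl aldehyde: the para hydroxyl and one ortho hydroxyl react, while the remaining ortho hydroxyl is held in a hydrogen bond to the carbonyl and should stay free.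

Step 2
Reactants: 2 2-hydroxy-4,6-bis(methoxymethoxy)benzaldehyde
Product: 3 2-(hydroxymethyl)-3,5-bis(methoxymethoxy)phenol
Conditions: NaBH4, THF/MeOH, 0 °C; pH 7 buffer, cold work-up, used at once
Reagents that add atoms: none
Why: Borohydride reduction of an aryl aldehyde; the acetal ethers are inert to hydride and base. The product is an electron-rich saligenin that ionises easily, so it is kept cold and neutral and taken directly into step 8.

Step 3
Reactants: 4 vanillin (4-hydroxy-3-methoxybenzaldehyde), 5 2-methylbut-3-yn-2-ol
Product: 7 3-methoxy-4-[(2-methylbut-3-yn-2-yl)oxy]benzaldehyde, via 2-methylbut-3-yn-2-yl trifluoroacetate 6 (not isolated)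
Conditions: 5, (CF3CO)2O, DBU, MeCN, −5 °C; then 4, DBU, CuCl2·2H2O (0.1 mol %), MeCN, −5 → 0 °C
Reagents that add atoms: none
Why: Copper-catalysed propargylic etherification of a phenol with a tertiary propargylic trifluoroacetate made in the flask; acidic phenols such as 4 are good partners, and the aldehyde is untouched.

Step 4
Reactants: 7 3-methoxy-4-[(2-methylbut-3-yn-2-yl)oxy]benzaldehyde
Product: 8 3-methoxy-4-[(2-methylbut-3-en-2-yl)oxy]benzaldehyde
Conditions: H2 (1 atm), Pd/CaCO3 poisoned with Pb(OAc)2 (Lindlar catalyst), quinoline, EtOAc, rt
Reagents that add atoms: none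
Why: Lindlar semihydrogenation stops at the terminal alkene and leaves the aldehyde alone. It is needed because heating the alkynyl ether would give a 2,2-dimethylchromene, not the prenyl phenol.

Step 5
Reactants: 8 3-methoxy-4-[(2-methylbut-3-en-2-yl)oxy]benzaldehyde
Product: 10 4-hydroxy-3-methoxy-5-(3-methylbut-2-en-1-yl)benzaldehyde, via ortho-dienone 9 (not isolated)
Conditions: PhNEt2, 130 °C
Reagents that add atoms: none
Why: Aromatic Claisen rearrangement: the [3,3] shift delivers the allyl terminus to the only free ortho carbon and transposes the tertiary ether into the linear prenyl chain, and dienone 9 tautomerises to the phenol. The amine solvent suppresses acid-promoted loss of the tertiary allyl group.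

Step 6
Reactants: 10 4-hydroxy-3-methoxy-5-(3-methylbut-2-en-1-yl)benzaldehyde
Product: 11 4-(tert-butyldimethylsilyloxy)-3-methoxy-5-(3-methylbut-2-en-1-yl)benzaldehyde
Conditions: TBSCl, imidazole, DMAP (cat.), DMF, rt
Reagents that add atoms: tert-butyldimethylsilyl chloride (TBSCl), CC(C)(C)[Si](C)(C)Cl
Why: Imidazole-promoted silylation of a phenol, which works for 2,6-disubstituted phenols of this kind. The silyl ether shields the phenol from the ylide and later keeps it away from the prenyl alkene under acid.

Step 7
Reactants: 11 4-(tert-butyldimethylsilyloxy)-3-methoxy-5-(3-methylbut-2-en-1-yl)benzaldehyde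
Product: 12 tert-butyl[2-methoxy-6-(3-methylbut-2-en-1-yl)-4-vinylphenoxy]dimethylsilane (4-silyloxy-3-methoxy-5-prenylstyrene)
Conditions: Ph3PCH3Br, KOtBu, THF, 0 °C → rt
Reagents that add atoms: methyltriphenylphosphonium bromide, C[P+](c1ccccc1)(c1ccccc1)c1ccccc1.[Br-]
Why: Wittig methylenation of an aryl aldehyde with a non-stabilised ylide; the phosphonium salt is kept in slight excess over the base so that no free alkoxide attacks the aryl silyl ether.

Step 8
Reactants: 3 2-(hydroxymethyl)-3,5-bis(methoxymethoxy)phenol (1.5 equiv), 12 4-silyloxy-3-methoxy-5-prenylstyrene
Product: 14 (2S)-2-[4-(tert-butyldimethylsilyloxy)-3-methoxy-5-(3-methylbut-2-en-1-yl)phenyl]-5,7-bis(methoxymethoxy)chromane, via o-quinone methide 13 (not isolated)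
Conditions: 3,3'-bis(2,4,6-triisopropylphenyl)-1,1'-binaphthyl-2,2'-diyl hydrogen phosphate [TRIP, 10 mol %, the enantiomer that delivers the (2S) product], 4 Å MS, PhMe, 0 °C → rt; 3 added slowly to 12 and catalyst
Reagents that add atoms: none
Why: The phosphoric acid activates the benzylic hydroxyl of 3 and water is lost, helped by the ortho hydroxyl and the two ether oxygens ortho and para to the benzylic carbon, to give o-quinone methide 13 held on the catalyst by a hydrogen bond from P–OH to the methide oxygen (in the limit, a hydroxybenzyl cation–phosphate ion pair). The terminal vinyl carbon of 12 attacks the methide carbon (new C3–C4 bond) while positive charge develops at the benzylic carbon, stabilised by the para silyloxy oxygen of ring B, and the methide oxygen closes onto it (new O1–C2 bond) in an asynchronous inverse-electron-demand oxa-Diels–Alder reaction. The closest known reaction type is the chiral phosphoric acid catalysed (4+2) cycloaddition of in situ o-quinone methides from o-hydroxybenzyl alcohols with styrenes to give 2-arylchromans, documented mainly for methides with an aryl group on the methide carbon; the unsubstituted but threefold oxygen-stabilised methide used here lies in the same class. Ring C closes as the six-membered ring of a (4+2) cycloaddition, with four atoms (O1, C8a, C4a, C4) from 13 and two (C2, C3) from 12; in the stepwise limit O1 captures the C2 benzylic cation in a six-membered closure. C2 is the only new stereocentre and is set by the chiral phosphate, whose 3,3'-aryl groups must leave one face of bound 13 open and hold the aryl group of 12 in one orientation, because both choices together decide between (2S) and (2R). Regiochemistry (aryl at C2, not C3) follows from polarity, the nucleophilic CH2 terminus meeting the electrophilic methide carbon. The step also needs the vinyl group to react in preference to the prenyl alkene, which conjugation with the oxygenated ring should secure, and cycloaddition to win over Friedel–Crafts capture of 13 by ring A of 3 or 14, which slow addition of 3 into an excess of 12 should secure. The weak acid and dry medium should leave the acetal and silyl ethers intact.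

Step 9
Reactants: 14 (2S)-flavan
Product: 15 (2S,4RS)-2-[4-(tert-butyldimethylsilyloxy)-3-methoxy-5-(3-methylbut-2-en-1-yl)phenyl]-5,7-bis(methoxymethoxy)chroman-4-ol (both C4 epimers)
Conditions: DDQ (1.1 equiv), CH2Cl2/pH 7 phosphate buffer, 0 °C
Reagents that add atoms: water, O
Why: Benzylic C–H oxidation by quinone hydride abstraction, the reaction type used for C4 functionalisation of 5,7-dialkoxyflavans. The C4 cation is stabilised by the oxygens at C5, C7 and C8a and is trapped by water, the buffer prevents re-ionisation of the carbinol, and C2 is not involved. Any ketone 16 formed by further oxidation is simply carried into step 10.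

Step 10
Reactants: 15 (2S,4RS)-flavan-4-ol
Product: 16 (2S)-2-[4-(tert-butyldimethylsilyloxy)-3-methoxy-5-(3-methylbut-2-en-1-yl)phenyl]-5,7-bis(methoxymethoxy)chroman-4-one
Conditions: Dess–Martin periodinane, pyridine, CH2Cl2, 0 °C → rt
Reagents that add atoms: none
Why: Dess–Martin oxidation of a secondary benzylic alcohol under buffered, near-neutral conditions; both C4 epimers converge on one ketone, and no base strong enough to open ring C is present, so C2 should be retained.

Step 11
Reactants: 16 (2S)-5,7-bis(methoxymethoxy)-4'-silyloxy flavanone
Product: 17 (2S)-2-[4-(tert-butyldimethylsilyloxy)-3-methoxy-5-(3-methylbut-2-en-1-yl)phenyl]-5,7-dihydroxychroman-4-one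
Conditions: 1 M HCl in MeOH, THF, 0 °C → rt
Reagents that add atoms: none
Why: Acid-catalysed acetal exchange of the aryl methoxymethyl ethers with methanol. The hindered aryl silyl ether, flanked by methoxy and prenyl groups, should survive and keep the 4'-oxygen from adding to the prenyl alkene. The temperature is kept low to avoid acid-promoted opening of ring C.

Step 12
Reactants: 17 (2S)-5,7-dihydroxy-4'-silyloxy flavanone
Product: 18 (2S)-5,7-dihydroxy-2-[4-hydroxy-3-methoxy-5-(3-methylbut-2-en-1-yl)phenyl]chroman-4-one (target)
Conditions: Bu4NF, AcOH (1:1), THF, 0 °C
Reagents that add atoms: none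
Why: Fluoride cleavage of an aryl silyl ether, driven by the Si–F bond. Acetic acid keeps the medium from turning basic, so retro-oxa-Michael opening of ring C and loss of the C2 configuration should be avoided, and the prenyl alkene is untouched.

## Compound list

1 | 2,4,6-trihydroxybenzaldehyde | O=Cc1c(O)cc(O)cc1O | starting material
2 | 2-hydroxy-4,6-bis(methoxymethoxy)benzaldehyde | O=Cc1c(O)cc(OCOC)cc1OCOC | intermediate
3 | 2-(hydroxymethyl)-3,5-bis(methoxymethoxy)phenol | OCc1c(O)cc(OCOC)cc1OCOC | intermediate
4 | vanillin (4-hydroxy-3-methoxybenzaldehyde) | COc1cc(C=O)ccc1O | starting material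
5 | 2-methylbut-3-yn-2-ol | CC(C)(O)C#C | starting material
6 | 2-methylbut-3-yn-2-yl trifluoroacetate | CC(C)(OC(=O)C(F)(F)F)C#C | intermediate (not isolated)
7 | 3-methoxy-4-[(2-methylbut-3-yn-2-yl)oxy]benzaldehyde | COc1cc(C=O)ccc1OC(C)(C)C#C | intermediate
8 | 3-methoxy-4-[(2-methylbut-3-en-2-yl)oxy]benzaldehyde | COc1cc(C=O)ccc1OC(C)(C)C=C | intermediate
9 | 5-methoxy-3-(3-methylbut-2-en-1-yl)-4-oxocyclohexa-1,5-diene-1-carbaldehyde (ortho-dienone, racemic) | COC1=CC(C=O)=CC(CC=C(C)C)C1=O | intermediate (not isolated)
10 | 4-hydroxy-3-methoxy-5-(3-methylbut-2-en-1-yl)benzaldehyde | COc1cc(C=O)cc(CC=C(C)C)c1O | intermediate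
11 | 4-(tert-butyldimethylsilyloxy)-3-methoxy-5-(3-methylbut-2-en-1-yl)benzaldehyde | COc1cc(C=O)cc(CC=C(C)C)c1O[Si](C)(C)C(C)(C)C | intermediate
12 | tert-butyl[2-methoxy-6-(3-methylbut-2-en-1-yl)-4-vinylphenoxy]dimethylsilane | C=Cc1cc(OC)c(O[Si](C)(C)C(C)(C)C)c(CC=C(C)C)c1 | intermediate
13 | 3,5-bis(methoxymethoxy)-6-methylidenecyclohexa-2,4-dien-1-one (o-quinone methide) | C=C1C(=O)C=C(OCOC)C=C1OCOC | intermediate (not isolated)
14 | (2S)-2-[4-(tert-butyldimethylsilyloxy)-3-methoxy-5-(3-methylbut-2-en-1-yl)phenyl]-5,7-bis(methoxymethoxy)chromane | COc1cc([C@@H]2CCc3c(OCOC)cc(OCOC)cc3O2)cc(CC=C(C)C)c1O[Si](C)(C)C(C)(C)C | intermediate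
15 | (2S,4RS)-2-[4-(tert-butyldimethylsilyloxy)-3-methoxy-5-(3-methylbut-2-en-1-yl)phenyl]-5,7-bis(methoxymethoxy)chroman-4-ol | COc1cc([C@@H]2CC(O)c3c(OCOC)cc(OCOC)cc3O2)cc(CC=C(C)C)c1O[Si](C)(C)C(C)(C)C | intermediate
16 | (2S)-2-[4-(tert-butyldimethylsilyloxy)-3-methoxy-5-(3-methylbut-2-en-1-yl)phenyl]-5,7-bis(methoxymethoxy)chroman-4-one | COc1cc([C@@H]2CC(=O)c3c(OCOC)cc(OCOC)cc3O2)cc(CC=C(C)C)c1O[Si](C)(C)C(C)(C)C | intermediate
17 | (2S)-2-[4-(tert-butyldimethylsilyloxy)-3-methoxy-5-(3-methylbut-2-en-1-yl)phenyl]-5,7-dihydroxychroman-4-one | COc1cc([C@@H]2CC(=O)c3c(O)cc(O)cc3O2)cc(CC=C(C)C)c1O[Si](C)(C)C(C)(C)C | intermediate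
18 | (2S)-5,7-dihydroxy-2-[4-hydroxy-3-methoxy-5-(3-methylbut-2-en-1-yl)phenyl]chroman-4-one | COc1cc([C@@H]2CC(=O)c3c(O)cc(O)cc3O2)cc(CC=C(C)C)c1O | target

## Step count and least certain steps

Total step count: 12. Longest linear sequence: 10 steps (steps 3 to 7, then 8 to 12, from vanillin 4).

**Step 8 (key step).** The most likely failure is insufficient enantiofacial control. With no substituent on the methide carbon, the catalyst must fix both the open face of 13 and the endo/exo orientation of the aryl group of 12, and a lapse in either lowers the enantiomeric excess. A second risk is self-alkylation, in which 13 is captured by the nucleophilic ring A (C6 or C8) of 3 or 14 instead of by the vinyl group.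
Fallback, setting out from 3 and 12 and returning at 16: the cycloaddition is run with an achiral acid (diphenyl phosphate, PhMe, rt) to give the racemic flavan F1. The conditions of steps 9 and 10 convert it into the racemic carbinol F2 and the racemic ketone F3. F3 is then resolved kinetically by asymmetric transfer hydrogenation with RuCl[(R,R)-TsDPEN](p-cymene) (divalent ruthenium), HCO2H/Et3N, EtOAc, rt, stopped near half conversion. The catalyst enantiomer is chosen so that the (2R)-ketone is reduced to the cis-(2R,4R)-flavan-4-ol F4, which is separated. The unreacted (2S)-ketone is 16.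

**Step 9.** The most likely failure is loss of a proton from C3 of the C4 cation in place of hydration, followed by further dehydrogenation of ring C, which would remove the C2 stereocentre. Competing hydride abstraction at the benzylic and allylic CH2 of the prenyl chain is a second risk.
Fallback, setting out from 2 and 12 and returning at 16: the C4 oxygen is brought in from the aldehyde carbon of 2 and no C–H oxidation is used. With trimethyl orthoformate and catalytic camphorsulfonic acid in CH2Cl2, the dimethyl acetal of 2 ionises to a methoxy-substituted o-quinone methide that adds 12 in the known three-component manner to give the racemic 4-methoxyflavan F5. Mild solvolysis (pyridinium p-toluenesulfonate, acetone/water) exchanges the labile benzylic methoxy group for hydroxyl to give the racemic carbinol F2. Dess–Martin oxidation then gives the racemic ketone F3, and the transfer-hydrogenation resolution described for step 8 delivers 16.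

**Step 2.** The most likely failure is self-condensation of the product during work-up and concentration: traces of acid ionise the saligenin to its methide, which is captured by ring A of a second molecule. Over-reduction of the benzylic C–O bond through the same methide is also possible.
Fallback, setting out from 2 and returning at 3: the neutral extract of the reduction is treated at once with phenylboronic acid and MgSO4 to give the cyclic boronate 5,7-bis(methoxymethoxy)-2-phenyl-4H-1,3,2-benzodioxaborinine F6. Here the phenolic oxygen is bound to boron and cannot expel the benzylic oxygen, so the compound can be crystallised and stored. Just before step 8, transesterification with one equivalent of propane-1,3-diol in PhMe releases 3, and the solution is used directly.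

**Step 11.** The most likely failure is acid-promoted addition to the prenyl double bond (addition of methanol or chloride, or ring closure onto the 4'-oxygen if the silyl ether is lost early), together with acid-catalysed opening and reclosure of ring C that erodes the configuration at C2.
Fallback, setting out from 16 and returning at 17: hydrolysis is replaced by a protecting-group exchange under non-protic conditions. Me3SiOTf and 2,2'-bipyridyl in MeCN at 0 °C convert the two aryl methoxymethyl ethers into aryl trimethylsilyl ethers, giving the (2S)-5,7-bis(trimethylsilyloxy) flavanone F7. This is not isolated; water added at the end of the reaction hydrolyses it to 17.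

## Further compounds

F1 | step 8 | racemic 2-[4-(tert-butyldimethylsilyloxy)-3-methoxy-5-(3-methylbut-2-en-1-yl)phenyl]-5,7-bis(methoxymethoxy)chromane | COc1cc(C2CCc3c(OCOC)cc(OCOC)cc3O2)cc(CC=C(C)C)c1O[Si](C)(C)C(C)(C)C
F2 | step 8 | racemic 2-[4-(tert-butyldimethylsilyloxy)-3-methoxy-5-(3-methylbut-2-en-1-yl)phenyl]-5,7-bis(methoxymethoxy)chroman-4-ol (C4 epimers) | COc1cc(C2CC(O)c3c(OCOC)cc(OCOC)cc3O2)cc(CC=C(C)C)c1O[Si](C)(C)C(C)(C)C
F3 | step 8 | racemic 2-[4-(tert-butyldimethylsilyloxy)-3-methoxy-5-(3-methylbut-2-en-1-yl)phenyl]-5,7-bis(methoxymethoxy)chroman-4-one | COc1cc(C2CC(=O)c3c(OCOC)cc(OCOC)cc3O2)cc(CC=C(C)C)c1O[Si](C)(C)C(C)(C)C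
F4 | step 8 | (2R,4R)-2-[4-(tert-butyldimethylsilyloxy)-3-methoxy-5-(3-methylbut-2-en-1-yl)phenyl]-5,7-bis(methoxymethoxy)chroman-4-ol (cis) | COc1cc([C@H]2C[C@@H](O)c3c(OCOC)cc(OCOC)cc3O2)cc(CC=C(C)C)c1O[Si](C)(C)C(C)(C)C
F5 | step 9 | racemic 2-[4-(tert-butyldimethylsilyloxy)-3-methoxy-5-(3-methylbut-2-en-1-yl)phenyl]-4-methoxy-5,7-bis(methoxymethoxy)chromane (C4 epimers) | COc1cc(C2CC(OC)c3c(OCOC)cc(OCOC)cc3O2)cc(CC=C(C)C)c1O[Si](C)(C)C(C)(C)C
F6 | step 2 | 5,7-bis(methoxymethoxy)-2-phenyl-4H-1,3,2-benzodioxaborinine | COCOc1cc(OCOC)c2COB(c3ccccc3)Oc2c1
F7 | step 11 | (2S)-2-[4-(tert-butyldimethylsilyloxy)-3-methoxy-5-(3-methylbut-2-en-1-yl)phenyl]-5,7-bis(trimethylsilyloxy)chroman-4-one | COc1cc([C@@H]2CC(=O)c3c(O[Si](C)(C)C)cc(O[Si](C)(C)C)cc3O2)cc(CC=C(C)C)c1O[Si](C)(C)C(C)(C)C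
A1 | alternative 1 | (R)-3-(tert-butyldimethylsilyloxy)-3-[3-methoxy-4-(methoxymethoxy)-5-(3-methylbut-2-en-1-yl)phenyl]propanoic acid | COc1cc([C@H](O[Si](C)(C)C(C)(C)C)CC(=O)O)cc(CC=C(C)C)c1OCOC
A2 | alternative 1 | 3,5-bis(methoxymethoxy)benzyne | COCOC1=CC(OCOC)=CC#C1
A3 | alternative 1 | (R)-3-(tert-butyldimethylsilyloxy)-1-[2-hydroxy-4,6-bis(methoxymethoxy)phenyl]-3-[3-methoxy-4-(methoxymethoxy)-5-(3-methylbut-2-en-1-yl)phenyl]propan-1-one | COc1cc([C@H](O[Si](C)(C)C(C)(C)C)CC(=O)c2c(O)cc(OCOC)cc2OCOC)cc(CC=C(C)C)c1OCOC
A4 | alternative 2 | 5,7-bis(tert-butyldimethylsilyloxy)-2-[4-(tert-butyldimethylsilyloxy)-3-methoxy-5-(3-methylbut-2-en-1-yl)phenyl]-4-methylidene-4H-1,3-benzodioxine | C=C1OC(c2cc(OC)c(O[Si](C)(C)C(C)(C)C)c(CC=C(C)C)c2)Oc2cc(O[Si](C)(C)C(C)(C)C)cc(O[Si](C)(C)C(C)(C)C)c21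
A5 | alternative 2 | (2S)-5,7-bis(tert-butyldimethylsilyloxy)-2-[4-(tert-butyldimethylsilyloxy)-3-methoxy-5-(3-methylbut-2-en-1-yl)phenyl]chroman-4-one | COc1cc([C@@H]2CC(=O)c3c(O[Si](C)(C)C(C)(C)C)cc(O[Si](C)(C)C(C)(C)C)cc3O2)cc(CC=C(C)C)c1O[Si](C)(C)C(C)(C)C
A6 | alternative 3 | 2-iodo-3,5-bis(methoxymethoxy)phenol | Oc1cc(OCOC)cc(OCOC)c1I
A7 | alternative 3 | carbon monoxide | [C-]#[O+]
A8 | alternative 3 | 5-ethynyl-1-methoxy-2-(methoxymethoxy)-3-(3-methylbut-2-en-1-yl)benzene | C#Cc1cc(OC)c(OCOC)c(CC=C(C)C)c1
A9 | alternative 3 | 5,7-bis(methoxymethoxy)-2-[3-methoxy-4-(methoxymethoxy)-5-(3-methylbut-2-en-1-yl)phenyl]-4H-chromen-4-one | COc1cc(-c2cc(=O)c3c(OCOC)cc(OCOC)cc3o2)cc(CC=C(C)C)c1OCOC
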